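## Retrosynthetic overview
1. The C6–C7 bond and the lactone C–O bond are cut together. A chromium-electrocatalytic Barbier macrocyclisation/lactonisation of bromo-enal 13 forms the ten-membered ring and the α-methylene-γ-butyrolactone last, in one step.
2. 13 comes from 3-methylfuran 12 by singlet-oxygen photooxygenation. The furan masks the (Z)-C3(=O)–C4(Me)=C5–C6HO unit, and the released C10–OH condenses on C3 to give the 3(2H)-furanone.
3. 12 comes from aldehyde 9 and methyl propiolate (Baylis–Hillman surrogate, then SN2′ bromination). The tiglate is installed by Mitsunobu inversion at C8.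
4. Furan ketone 5 comes from lactone 3 and the dianion of commercial (Z)-enynol 4, which supplies C2–C6 and C15 with the Z geometry already in place.
5. 3 comes from the L-glutamic-acid-derived lactone 1 by two face-selective enolate reactions (C8 bought, C10 controlled by it). Ring order: temporary furan, then furanone, then carbocycle and lactone together.

Assumption: germacrane numbering (C1–C15) is used for atom labels, and 1, 4, 6 and 10 are taken as catalogue chemicals.

## Route

**Step 1**
Reactants: 1, (S)-5-(trityloxymethyl)dihydrofuran-2(3H)-one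
Product: 2, (3R,5S)-3-methyl-5-(trityloxymethyl)dihydrofuran-2(3H)-one (CH3 trans to CH2OTr)
Conditions: LDA, THF, −78 °C; MeI, −78 → −40 °C
Reagents that add atoms: methyl iodide, CI
Why: This is a γ-lactone enolate alkylation in which MeI enters anti to the bulky CH2OTr group; the new centre is planarised again in step 2, so its ratio does not matter.

**Step 2**
Reactants: 2
Product: 3, (3R,5S)-3-methyl-3-(triethylsilyloxy)-5-(trityloxymethyl)dihydrofuran-2(3H)-one (OSiEt3 trans, CH3 cis to CH2OTr)
Conditions: KHMDS, THF, −78 °C; O2, P(OEt)3; then Et3SiCl, −78 °C → rt (one pot)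
Reagents that add atoms: dioxygen, O=O; chlorotriethylsilane, CC[Si](Cl)(CC)CC
Why: This is an enolate oxygenation with in-situ phosphite reduction and silyl trapping, in which oxygen attacks the trisubstituted enolate on the face opposite CH2OTr, so the bought C8 centre sets C10 as R.

**Step 3**
Reactants: 3; 4, (Z)-3-methylpent-2-en-4-yn-1-ol
Product: 5, (3R,5S)-5-hydroxy-3-methyl-1-(3-methylfuran-2-yl)-3-(triethylsilyloxy)-6-(trityloxy)hexan-2-one
Conditions: 4 (2 equiv), n-BuLi (4 equiv), THF, −78 → 0 °C; 3, −78 → −30 °C; AcOH; crude + AgNO3/SiO2 (10 mol %), CH2Cl2, rt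
Reagents that add atoms: none
Why: Acetylide addition to the lactone stops at the lactolate, and the released (Z)-hydroxy-enynone undergoes 5-exo-dig oxa-Michael addition and aromatisation (enynol-to-furan cycloisomerisation); no stereocentre is touched, and the furan protects C3, C6 and the Z alkene at once.

**Step 4**
Reactants: 5; 6, tiglic acid
Product: 7, (2R,4R)-4-methyl-6-(3-methylfuran-2-yl)-5-oxo-4-(triethylsilyloxy)-1-(trityloxy)hexan-2-yl (E)-2-methylbut-2-enoate
Conditions: 6 (3 equiv), PPh3, DIAD, toluene, 0 °C → rt
Reagents that add atoms: tiglic acid, C/C=C(\C)C(=O)O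
Why: This Mitsunobu esterification is an SN2 displacement that installs the tiglate and inverts C8 from S to the required R in one operation; the tertiary silyl ether and the hindered ketone are inert.

**Step 5**
Reactants: 7
Product: 8, (2R,4R)-1-hydroxy-4-methyl-6-(3-methylfuran-2-yl)-5-oxo-4-(triethylsilyloxy)hexan-2-yl (E)-2-methylbut-2-enoate
Conditions: CSA (10 mol %), MeOH–CH2Cl2 (1:4), 0 °C, short contact
Reagents that add atoms: none
Why: This is an acid-catalysed SN1 detritylation, where the primary trityl ether ionises far faster than the hindered tertiary TES ether cleaves and the conjugated, α-branched tigloyl group migrates slowly at 0 °C.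

**Step 6**
Reactants: 8
Product: 9, (2R,4R)-4-methyl-6-(3-methylfuran-2-yl)-1,5-dioxo-4-(triethylsilyloxy)hexan-2-yl (E)-2-methylbut-2-enoate
Conditions: Dess–Martin periodinane, NaHCO3, CH2Cl2, 0 °C; used crude
Reagents that add atoms: none
Why: This buffered Dess–Martin oxidation is neutral enough to keep the α-acyloxy aldehyde centre (C8) intact, and the silylated C10–O cannot form a lactol that would over-oxidise.

**Step 7**
Reactants: 9; 10, methyl propiolate
Product: 11, methyl (3RS,4R,6R)-3-hydroxy-6-methyl-2-methylidene-8-(3-methylfuran-2-yl)-7-oxo-4-[(E)-2-methylbut-2-enoyloxy]-6-(triethylsilyloxy)octanoate (C7 epimers, both used)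
Conditions: i-Bu2AlH, NMO, THF, 0 °C; 10; then 9, −20 → 0 °C; cold dilute acid quench
Reagents that add atoms: methyl propiolate, C#CC(=O)OC
Why: This vinylalumination is a non-basic Baylis–Hillman surrogate in which the α-(methoxycarbonyl)vinylalane adds to the aldehyde in preference to the hindered ketone, avoids amine-induced epimerisation at C8, and creates a carbinol centre that is erased in step 8.

**Step 8**
Reactants: 11
Product: 12, methyl (2Z,4R,6R)-2-(bromomethyl)-6-methyl-8-(3-methylfuran-2-yl)-7-oxo-4-[(E)-2-methylbut-2-enoyloxy]-6-(triethylsilyloxy)oct-2-enoate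
Conditions: PBr3 (0.5 equiv), Et2O, −20 → 0 °C
Reagents that add atoms: phosphorus tribromide, BrP(Br)Br
Why: This SN2′ bromination of a Baylis–Hillman alcohol converges both C7 epimers on the thermodynamic (Z)-2-(bromomethyl)enoate (C8 cis to CH2Br).

**Step 9**
Reactants: 12
Product: 13, methyl (2Z,4R)-2-(bromomethyl)-4-[(E)-2-methylbut-2-enoyloxy]-5-{(2R)-2-methyl-3-oxo-5-[(2Z)-4-oxobut-2-en-2-yl]-2,3-dihydrofuran-2-yl}pent-2-enoate
Conditions: O2, tetraphenylporphyrin (cat.), white LED, CH2Cl2, −78 °C; Me2S, −78 → −20 °C; then HF·pyridine, MeCN, 0 °C (one pot)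
Reagents that add atoms: dioxygen, O=O
Why: [4+2] photooxygenation of the electron-rich furan (the electron-poor enoates are inert to 1O2) and reduction give the cis-4-oxo-enal with its Z geometry inherited from the ring, and unmasking C10–OH triggers the standard cyclodehydration of an α′-hydroxy-1,3-diketone to the 3(2H)-furanone; no stereocentre is touched.

**Step 10**
Reactants: 13
Product: 14, atripliciolide tiglate (6R,7R,8R,10R; 4Z)
Conditions: CrCl2 (20 mol %), Cp2ZrCl2 (1.2 equiv), LiCl, n-Bu4NPF6 (0.1 M), DMF–THF, undivided cell, Al(+)|Ni foam(−), 1.5 mA (about 2.3 F mol−1), 13 added over 12 h (final 2 mM), rt; then PPTS, CH2Cl2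
Reagents that add atoms: none
Why: Proposed new method: Cr(II), regenerated at the cathode at a potential less negative than those needed to reduce the dienal or the C–Br bond directly, converts the allylic bromide by two one-electron steps into a 2-(methoxycarbonyl)allyl–Cr(III) species that adds aldehyde-selectively through its γ-carbon C7 to the tethered enal C6, after which Cp2ZrCl2/Al(III) removes the alkoxide from Cr to turn the catalyst over and the C6 alkoxide lactonises on the methyl ester, so the carbocycle, the lactone and the exocyclic methylene form in one operation; because the six-carbon bridge across the 2,5-positions of the furanone is only just long enough, closure is expected only from an extended C5–C6···C7–C8–C9 array, which means C5 and C8 antiperiplanar about the forming bond (anti adduct, hence the trans-lactone and 6R with 7R) and C8–C9 antiperiplanar to the forming bond with H8 eclipsing C7=C11 (A1,3 minimum, OTig outside), a geometry that exposes the C7 face giving 7R from 8R while C10 fixes the furanone face spanned by the bridge; the closest known reaction types are stoichiometric CrCl2 (Nozaki–Hiyama–Kishi/Barbier) macrocyclisations of ω-formyl 2-(bromomethyl)enoates to germacranolide lactones and intermolecular Cr-electrocatalytic NHK couplings, and I know of no electrocatalytic medium-ring allylation–lactonisation of either type.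

## Compound list
| No. | Name | SMILES | Role |
|---|---|---|---|
| 1 | (S)-5-(trityloxymethyl)dihydrofuran-2(3H)-one | O=C1CC[C@@H](COC(c2ccccc2)(c2ccccc2)c2ccccc2)O1 | starting material |
| 2 | (3R,5S)-3-methyl-5-(trityloxymethyl)dihydrofuran-2(3H)-one | O=C1[C@H](C)C[C@@H](COC(c2ccccc2)(c2ccccc2)c2ccccc2)O1 | intermediate |
| 3 | (3R,5S)-3-methyl-3-(triethylsilyloxy)-5-(trityloxymethyl)dihydrofuran-2(3H)-one | O=C1[C@](C)(O[Si](CC)(CC)CC)C[C@@H](COC(c2ccccc2)(c2ccccc2)c2ccccc2)O1 | intermediate |
| 4 | (Z)-3-methylpent-2-en-4-yn-1-ol | OC/C=C(/C)C#C | starting material |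
| 5 | (3R,5S)-5-hydroxy-3-methyl-1-(3-methylfuran-2-yl)-3-(triethylsilyloxy)-6-(trityloxy)hexan-2-one | Cc1ccoc1CC(=O)[C@](C)(O[Si](CC)(CC)CC)C[C@H](O)COC(c1ccccc1)(c1ccccc1)c1ccccc1 | intermediate |
| 6 | tiglic acid | C/C=C(\C)C(=O)O | starting material |
| 7 | (2R,4R)-4-methyl-6-(3-methylfuran-2-yl)-5-oxo-4-(triethylsilyloxy)-1-(trityloxy)hexan-2-yl tiglate | Cc1ccoc1CC(=O)[C@](C)(O[Si](CC)(CC)CC)C[C@@H](OC(=O)/C(C)=C/C)COC(c1ccccc1)(c1ccccc1)c1ccccc1 | intermediate |
| 8 | (2R,4R)-1-hydroxy-4-methyl-6-(3-methylfuran-2-yl)-5-oxo-4-(triethylsilyloxy)hexan-2-yl tiglate | Cc1ccoc1CC(=O)[C@](C)(O[Si](CC)(CC)CC)C[C@@H](OC(=O)/C(C)=C/C)CO | intermediate |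
| 9 | (2R,4R)-4-methyl-6-(3-methylfuran-2-yl)-1,5-dioxo-4-(triethylsilyloxy)hexan-2-yl tiglate | Cc1ccoc1CC(=O)[C@](C)(O[Si](CC)(CC)CC)C[C@@H](OC(=O)/C(C)=C/C)C=O | intermediate |
| 10 | methyl propiolate | C#CC(=O)OC | starting material |
| 11 | methyl (3RS,4R,6R)-3-hydroxy-6-methyl-2-methylidene-8-(3-methylfuran-2-yl)-7-oxo-4-(tigloyloxy)-6-(triethylsilyloxy)octanoate | Cc1ccoc1CC(=O)[C@](C)(O[Si](CC)(CC)CC)C[C@@H](OC(=O)/C(C)=C/C)C(O)C(=C)C(=O)OC | intermediate |
| 12 | methyl (2Z,4R,6R)-2-(bromomethyl)-6-methyl-8-(3-methylfuran-2-yl)-7-oxo-4-(tigloyloxy)-6-(triethylsilyloxy)oct-2-enoate | Cc1ccoc1CC(=O)[C@](C)(O[Si](CC)(CC)CC)C[C@@H](OC(=O)/C(C)=C/C)/C=C(\CBr)C(=O)OC | intermediate |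
| 13 | methyl (2Z,4R)-2-(bromomethyl)-4-(tigloyloxy)-5-{(2R)-2-methyl-3-oxo-5-[(2Z)-4-oxobut-2-en-2-yl]-2,3-dihydrofuran-2-yl}pent-2-enoate | O=C/C=C(/C)C1=CC(=O)[C@@](C)(C[C@@H](OC(=O)/C(C)=C/C)/C=C(\CBr)C(=O)OC)O1 | intermediate |
| 14 | atripliciolide tiglate | C=C1C(=O)O[C@@H]2/C=C(/C)C3=CC(=O)[C@@](C)(C[C@@H](OC(=O)/C(C)=C/C)[C@@H]12)O3 | target |

## Summary
Total steps: 10. Longest linear sequence: 10 (from 1). Compounds 4, 6 and 10 are used as purchased.

**Steps most likely to fail**

1. **Step 10 (the new step).**
   - Risks: strain in the oxa-bridged ten-membered transition state; 1,4-elimination of tiglate from the allylchromium to give a diene; formation of the wrong C6/C7 diastereomer.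
   - Fallback (known chemistry, different ring order): close the carbocycle before the furanone exists.
     - Add the acetylide of O-TBS-protected 4 to 3, and elaborate the product to the acyclic α′-silyloxy-ynone enal bromide.
     - Carry out a classical stoichiometric CrCl2 Barbier macrocyclisation to the less strained cyclodecenynone lactone.
     - Desilylate and form the furanone last by Au(I)-catalysed transannular 5-endo-dig cyclisation.

2. **Step 9.**
   - Risks: the 1,3-diketone carbon C2 may add to the C6 aldehyde (cyclopentenone aldol); the enal may isomerise from Z to E; Me2S may alkylate on the bromide.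
   - Fallback: drop the furan mask.
     - Use the O-TBS enynol acetylide.
     - Cyclise the α′-hydroxy ynone directly to the 3(2H)-furanone with cationic Au(I).
     - Reveal the enal at the end by HF·pyridine and then MnO2 (about three more steps).

3. **Step 4.**
   - Risks: a sluggish Mitsunobu reaction; lactol or ketone participation leading to retention or elimination.
   - Fallback: avoid inversion altogether.
     - Start from the enantiomeric (R)-trityl lactone.
     - Reverse the enolate sequence: hydroxylation, O-silylation, then methylation anti to CH2OTr. This gives the (8R,10R) relationship directly.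
     - After acetylide opening, acylate C8–OH with retention using tiglic anhydride/DMAP.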